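**Retrosynthetic overview**
1. Target 15 = (2S,3S,2''R,3''S); unit 1 (4-methoxyphenyl; C2, C3) is 2,3-cis and unit 2 (4-hydroxyphenyl; C2'', C3'') is 2'',3''-trans. 15 comes from pentabenzyl ether 14 by hydrogenolysis.
2. The pyranone ring of unit 1 is closed last: the O1–C2 bond is formed by a catalyst-controlled 6-endo oxa-Michael addition with kinetic C3 protonation of the α-branched 2'-hydroxychalcone 12.
3. 12 comes from a Claisen–Schmidt condensation of anisaldehyde on the pendant ketone of flavanone 10. The pyranone ring of unit 2 is closed first: the O1''–C2'' bond is formed by oxa-Michael closure of mono-chalcone 7 with the pseudo-enantiomeric catalyst, because the two C2 centres have opposite configurations.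
4. 7 comes from mono-condensation of 4-(benzyloxy)benzaldehyde with the symmetric 1,4-diketone 5. Its central C3–C3'' bond is bought as a succinyl unit (aryllithium from 1 plus bis-Weinreb amide 2, then chelation-controlled mono-debenzylation).
5. Ring order: unit 2 pyranone (step 4), then unit 1 pyranone (step 6); all benzene rings are bought.

Assumption: 1 and 2 are bought as catalogue compounds, and the facial sense of the two pseudo-enantiomeric cinchona squaramides is not assigned in advance; the one that gives 2''R is meant in step 4, and the one that gives 2S in step 6.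

Step 1
Reactants: 1 1,3,5-tris(benzyloxy)benzene; 2 N1,N4-dimethoxy-N1,N4-dimethylbutanediamide
Product: 4 1,4-bis[2,4,6-tris(benzyloxy)phenyl]butane-1,4-dione, via aryllithium 3 (not isolated)
Conditions: 1 (2.3 equiv), n-BuLi (2.3 equiv), THF, 0 °C; then 2 (1 equiv), −78 °C → rt; aq NH4Cl
Reagents that add atoms: none
Why: Directed ortho-lithiation between two benzyloxy groups followed by Weinreb ketone synthesis, in which each amide accepts exactly one aryl group, so the diketone carrying the future C3–C3'' bond is made in one operation; no stereocentre is formed.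

Step 2
Reactants: 4 1,4-bis[2,4,6-tris(benzyloxy)phenyl]butane-1,4-dione
Product: 5 1,4-bis[2,4-bis(benzyloxy)-6-hydroxyphenyl]butane-1,4-dione
Conditions: BCl3 (2.2 equiv), CH2Cl2, −78 °C; then H2O
Reagents that add atoms: none
Why: Chelation-controlled aryl benzyl ether cleavage, in which BCl3 bound to each ketone oxygen removes one flanking benzyl group and the resulting boron aryloxide chelate shields the second ortho ether, while the para ethers are inert at −78 °C; no stereocentre is formed.

Step 3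
Reactants: 5 1,4-bis[2,4-bis(benzyloxy)-6-hydroxyphenyl]butane-1,4-dione; 6 4-(benzyloxy)benzaldehyde
Product: 7 (2E)-1,4-bis[2,4-bis(benzyloxy)-6-hydroxyphenyl]-2-[4-(benzyloxy)benzylidene]butane-1,4-dione
Conditions: 5 (2 equiv), 6 (1 equiv), BF3·OEt2 (4 equiv), 1,4-dioxane, 25 °C; aq work-up, excess 5 recovered
Reagents that add atoms: none
Why: Lewis-acid (BF3) Claisen–Schmidt condensation, in which boron bound to the o-hydroxyaryl ketone acidifies the α-CH2 and holds the phenol oxygen back from the new enone, so the open E-chalcone is obtained and the twofold excess of 5 favours the mono-adduct; no stereocentre is formed.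

Step 4
Reactants: 7 (2E)-1,4-bis[2,4-bis(benzyloxy)-6-hydroxyphenyl]-2-[4-(benzyloxy)benzylidene]butane-1,4-dione
Product: 10 (2R,3S)-5,7-bis(benzyloxy)-2-[4-(benzyloxy)phenyl]-3-{2-[2,4-bis(benzyloxy)-6-hydroxyphenyl]-2-oxoethyl}chroman-4-one, via enol 8 (not isolated), via cis epimer 9 (not isolated)
Conditions: N-[3,5-bis(trifluoromethyl)phenyl]squaramide of 9-amino-9-deoxy-epi-quinidine or 9-amino-9-deoxy-epi-quinine (10 mol%, pseudo-enantiomer chosen for the 2R configuration of 10), PhMe, 25 °C; then 1,8-diazabicyclo[5.4.0]undec-7-ene (10 mol%), 0 °C, 30 min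
Reagents that add atoms: none
Why: Proposed new method: bifunctional tertiary-amine/squaramide catalysis of the 6-endo oxa-Michael closure of an α-branched, non-activated 2'-hydroxychalcone, in which the quinuclidine takes the phenol proton while the squaramide binds the enone carbonyl, so the phenoxide adds to one face of the β-carbon inside a chiral ion pair and sets C2'' (R); ketonisation of enol 8 is not selective at C3'', so the amidine base then epimerises cis epimer 9 to the more stable trans isomer 10 (aryl and side chain both equatorial) faster than the ring can reopen; the closest known reaction type is the cinchona thiourea- or squaramide-catalysed oxa-Michael cyclisation of α-carboxylate-activated 2'-hydroxychalcones to flavanones.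

Step 5
Reactants: 10 (2R,3S)-5,7-bis(benzyloxy)-2-[4-(benzyloxy)phenyl]-3-{2-[2,4-bis(benzyloxy)-6-hydroxyphenyl]-2-oxoethyl}chroman-4-one; 11 4-methoxybenzaldehyde
Product: 12 (2R,3S)-5,7-bis(benzyloxy)-2-[4-(benzyloxy)phenyl]-3-[(1E)-3-[2,4-bis(benzyloxy)-6-hydroxyphenyl]-1-(4-methoxyphenyl)-3-oxoprop-1-en-2-yl]chroman-4-one
Conditions: 11 (1.5 equiv), BF3·OEt2 (4 equiv), 1,4-dioxane, 25 °C; aq work-up
Reagents that add atoms: none
Why: Second BF3-mediated Claisen–Schmidt condensation at the only CH2 left, which is activated by boron binding to the free o-hydroxyaryl ketone while the flavanone ketone (no free phenol, tertiary α-carbon) stays out; the non-basic medium leaves C2''/C3'' untouched and the phenol stays on boron until work-up, so the open E-enone is isolated.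

Step 6
Reactants: 12 (2R,3S)-5,7-bis(benzyloxy)-2-[4-(benzyloxy)phenyl]-3-[(1E)-3-[2,4-bis(benzyloxy)-6-hydroxyphenyl]-1-(4-methoxyphenyl)-3-oxoprop-1-en-2-yl]chroman-4-one
Product: 14 (2S,3S)-5,7-bis(benzyloxy)-3-{(2R,3S)-5,7-bis(benzyloxy)-2-[4-(benzyloxy)phenyl]-4-oxochroman-3-yl}-2-(4-methoxyphenyl)chroman-4-one, via enol 13 (not isolated)
Conditions: N-[3,5-bis(trifluoromethyl)phenyl]squaramide of 9-amino-9-deoxy-epi-quinidine or 9-amino-9-deoxy-epi-quinine (15 mol%, the pseudo-enantiomer that furnishes the 2S centre of 14), PhMe, 0 °C; cold filtration through silica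
Reagents that add atoms: none
Why: Proposed new method: the same oxa-Michael manifold run with the pseudo-enantiomeric catalyst and stopped at the kinetic product, in which the phenol oxygen is delivered to the opposite face of the anisyl-bearing β-carbon to set C2 (S); in enol 13 allylic strain with the bulky C3 substituent pushes the 2-aryl group pseudo-axial, so the quinuclidinium proton reaches C3 anti to the aryl group and leaves aryl and flavanonyl cis (3S), and the weak base at 0 °C does not re-enolise the product; because 12 is already enantio-enriched, any mis-selection ends up as separable diastereomers; the closest known reaction types are the organocatalytic oxa-Michael cyclisation to flavanones and the kinetic cis-selective protonation of 2-aryl-3-substituted chromanone enolates.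

Step 7
Reactants: 14 (2S,3S)-5,7-bis(benzyloxy)-3-{(2R,3S)-5,7-bis(benzyloxy)-2-[4-(benzyloxy)phenyl]-4-oxochroman-3-yl}-2-(4-methoxyphenyl)chroman-4-one
Product: 15 (2S,3S)-5,7-dihydroxy-3-[(2R,3S)-5,7-dihydroxy-2-(4-hydroxyphenyl)-4-oxochroman-3-yl]-2-(4-methoxyphenyl)chroman-4-one
Conditions: H2 (1 atm), 10% Pd/C, EtOAc/THF, 25 °C; stopped after 5 equiv H2
Reagents that add atoms: none
Why: Neutral hydrogenolysis of the five aryl benzyl ethers leaves the methyl ether in place, and with no acid or base present the epimerisable C3/C3'' and the ring-opening-prone C2/C2'' centres are preserved.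

**Compound list**
1 | 1,3,5-tris(benzyloxy)benzene | c1c(OCc2ccccc2)cc(OCc2ccccc2)cc1OCc1ccccc1 | starting material
2 | N1,N4-dimethoxy-N1,N4-dimethylbutanediamide | CON(C)C(=O)CCC(=O)N(C)OC | starting material
3 | 2,4,6-tris(benzyloxy)phenyllithium | [Li]c1c(OCc2ccccc2)cc(OCc2ccccc2)cc1OCc1ccccc1 | intermediate (not isolated)
4 | 1,4-bis[2,4,6-tris(benzyloxy)phenyl]butane-1,4-dione | O=C(CCC(=O)c1c(OCc2ccccc2)cc(OCc2ccccc2)cc1OCc1ccccc1)c1c(OCc2ccccc2)cc(OCc2ccccc2)cc1OCc1ccccc1 | intermediate
5 | 1,4-bis[2,4-bis(benzyloxy)-6-hydroxyphenyl]butane-1,4-dione | O=C(CCC(=O)c1c(O)cc(OCc2ccccc2)cc1OCc1ccccc1)c1c(O)cc(OCc2ccccc2)cc1OCc1ccccc1 | intermediate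
6 | 4-(benzyloxy)benzaldehyde | O=Cc1ccc(OCc2ccccc2)cc1 | starting material
7 | (2E)-1,4-bis[2,4-bis(benzyloxy)-6-hydroxyphenyl]-2-[4-(benzyloxy)benzylidene]butane-1,4-dione | O=C(c1c(O)cc(OCc2ccccc2)cc1OCc1ccccc1)/C(CC(=O)c1c(O)cc(OCc2ccccc2)cc1OCc1ccccc1)=C/c1ccc(OCc2ccccc2)cc1 | intermediate
8 | 1-[2,4-bis(benzyloxy)-6-hydroxyphenyl]-2-{(2S)-5,7-bis(benzyloxy)-2-[4-(benzyloxy)phenyl]-4-hydroxy-2H-chromen-3-yl}ethan-1-one (enol of 9/10; same spatial arrangement at C2 as in 10, the descriptor reads S because C3 is trigonal) | O=C(CC1=C(O)c2c(OCc3ccccc3)cc(OCc3ccccc3)cc2O[C@H]1c1ccc(OCc2ccccc2)cc1)c1c(O)cc(OCc2ccccc2)cc1OCc1ccccc1 | intermediate (not isolated)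
9 | (2R,3R)-5,7-bis(benzyloxy)-2-[4-(benzyloxy)phenyl]-3-{2-[2,4-bis(benzyloxy)-6-hydroxyphenyl]-2-oxoethyl}chroman-4-one (cis) | O=C(C[C@H]1C(=O)c2c(OCc3ccccc3)cc(OCc3ccccc3)cc2O[C@H]1c1ccc(OCc2ccccc2)cc1)c1c(O)cc(OCc2ccccc2)cc1OCc1ccccc1 | intermediate (not isolated)
10 | (2R,3S)-5,7-bis(benzyloxy)-2-[4-(benzyloxy)phenyl]-3-{2-[2,4-bis(benzyloxy)-6-hydroxyphenyl]-2-oxoethyl}chroman-4-one (trans) | O=C(C[C@@H]1C(=O)c2c(OCc3ccccc3)cc(OCc3ccccc3)cc2O[C@H]1c1ccc(OCc2ccccc2)cc1)c1c(O)cc(OCc2ccccc2)cc1OCc1ccccc1 | intermediate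
11 | 4-methoxybenzaldehyde | COc1ccc(C=O)cc1 | starting material
12 | (2R,3S)-5,7-bis(benzyloxy)-2-[4-(benzyloxy)phenyl]-3-[(1E)-3-[2,4-bis(benzyloxy)-6-hydroxyphenyl]-1-(4-methoxyphenyl)-3-oxoprop-1-en-2-yl]chroman-4-one | O=C(c1c(O)cc(OCc2ccccc2)cc1OCc1ccccc1)/C(=C/c1ccc(OC)cc1)[C@@H]1C(=O)c2c(OCc3ccccc3)cc(OCc3ccccc3)cc2O[C@H]1c1ccc(OCc2ccccc2)cc1 | intermediate
13 | (2R,3S)-5,7-bis(benzyloxy)-2-[4-(benzyloxy)phenyl]-3-[(2R)-5,7-bis(benzyloxy)-4-hydroxy-2-(4-methoxyphenyl)-2H-chromen-3-yl]chroman-4-one (enol of 14; the enol C2 has the spatial arrangement of 2S in 14) | COc1ccc([C@H]2Oc3cc(OCc4ccccc4)cc(OCc4ccccc4)c3C(O)=C2[C@@H]2C(=O)c3c(OCc4ccccc4)cc(OCc4ccccc4)cc3O[C@H]2c2ccc(OCc3ccccc3)cc2)cc1 | intermediate (not isolated)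
14 | (2S,3S)-5,7-bis(benzyloxy)-3-{(2R,3S)-5,7-bis(benzyloxy)-2-[4-(benzyloxy)phenyl]-4-oxochroman-3-yl}-2-(4-methoxyphenyl)chroman-4-one | COc1ccc([C@H]2Oc3cc(OCc4ccccc4)cc(OCc4ccccc4)c3C(=O)[C@H]2[C@@H]2C(=O)c3c(OCc4ccccc4)cc(OCc4ccccc4)cc3O[C@H]2c2ccc(OCc3ccccc3)cc2)cc1 | intermediate
15 | (2S,3S)-5,7-dihydroxy-3-[(2R,3S)-5,7-dihydroxy-2-(4-hydroxyphenyl)-4-oxochroman-3-yl]-2-(4-methoxyphenyl)chroman-4-one | COc1ccc([C@H]2Oc3cc(O)cc(O)c3C(=O)[C@H]2[C@@H]2C(=O)c3c(O)cc(O)cc3O[C@H]2c2ccc(O)cc2)cc1 | target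

**Totals**
Total step count: 7. Longest linear sequence: 7 steps (1 → 15). Seven steps is the shortest sequence found in which both C2 centres are set under catalyst control.

**Steps most likely to fail**

Step 4 (new method): the electron-rich, α-branched enone may cyclise slowly or with low selectivity. The fallback sets out from 5 and comes back at 10, by-passing 7. Compounds 5 and 6 are condensed with pyrrolidine in EtOH at 60 °C (Kabbe condensation). The ring closes in the same flask under thermodynamic control to the racemic trans-flavanone, that is 10 together with (2S,3R)-5,7-bis(benzyloxy)-2-[4-(benzyloxy)phenyl]-3-{2-[2,4-bis(benzyloxy)-6-hydroxyphenyl]-2-oxoethyl}chroman-4-one F1. Preparative chiral SFC removes F1 and gives 10.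

Step 5: the CH2 sits next to a tertiary carbon and may condense slowly, and prolonged BF3 contact could open the flavanone ring or start a Paal–Knorr furan closure of the 1,4-diketone. The fallback sets out from 10 and comes back at 12. The pendant ketone is enolised regioselectively with Bu2BOTf and iPr2NEt (CH2Cl2, −78 °C, one extra equivalent for the phenol) and treated with 11. This directed aldol addition gives (2R,3S)-5,7-bis(benzyloxy)-2-[4-(benzyloxy)phenyl]-3-[1-[2,4-bis(benzyloxy)-6-hydroxyphenyl]-3-hydroxy-3-(4-methoxyphenyl)-1-oxopropan-2-yl]chroman-4-one F2, a syn-aldol mixture at the two new centres, which does not matter. Dehydration with catalytic p-toluenesulfonic acid in CH2Cl2 at 0 °C gives 12.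

Step 6 (new method): the catalyst may fail to override the bias of the existing C3'' centre, or the cis product may epimerise. The fallback uses known chemistry, sets out from 10 and comes back at 14, by-passing 12. An anti-selective boron aldol reaction (Cy2BCl, Et3N, E-enolate, then 11) gives, after chromatographic separation from the other anti diastereomer, (2R,3S)-5,7-bis(benzyloxy)-2-[4-(benzyloxy)phenyl]-3-[(2S,3R)-1-[2,4-bis(benzyloxy)-6-hydroxyphenyl]-3-hydroxy-3-(4-methoxyphenyl)-1-oxopropan-2-yl]chroman-4-one F3. Mitsunobu ring closure (PPh3, DIAD, THF, 0 °C) lets the phenol displace the activated carbinol with inversion, which gives the cis-(2S,3S) ring of 14. The risk there is partial ionisation at the p-methoxybenzylic carbon.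

**Further compounds**
F1 | step 4 | (2S,3R)-5,7-bis(benzyloxy)-2-[4-(benzyloxy)phenyl]-3-{2-[2,4-bis(benzyloxy)-6-hydroxyphenyl]-2-oxoethyl}chroman-4-one (enantiomer of 10) | O=C(C[C@H]1C(=O)c2c(OCc3ccccc3)cc(OCc3ccccc3)cc2O[C@@H]1c1ccc(OCc2ccccc2)cc1)c1c(O)cc(OCc2ccccc2)cc1OCc1ccccc1
F2 | step 5 | (2R,3S)-5,7-bis(benzyloxy)-2-[4-(benzyloxy)phenyl]-3-[1-[2,4-bis(benzyloxy)-6-hydroxyphenyl]-3-hydroxy-3-(4-methoxyphenyl)-1-oxopropan-2-yl]chroman-4-one (mixture at the two new centres) | O=C(c1c(O)cc(OCc2ccccc2)cc1OCc1ccccc1)C(C(O)c1ccc(OC)cc1)[C@@H]1C(=O)c2c(OCc3ccccc3)cc(OCc3ccccc3)cc2O[C@H]1c1ccc(OCc2ccccc2)cc1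
F3 | step 6 | (2R,3S)-5,7-bis(benzyloxy)-2-[4-(benzyloxy)phenyl]-3-[(2S,3R)-1-[2,4-bis(benzyloxy)-6-hydroxyphenyl]-3-hydroxy-3-(4-methoxyphenyl)-1-oxopropan-2-yl]chroman-4-one | COc1ccc([C@H](O)[C@@H](C(=O)c2c(O)cc(OCc3ccccc3)cc2OCc2ccccc2)[C@@H]2C(=O)c3c(OCc4ccccc4)cc(OCc4ccccc4)cc3O[C@H]2c2ccc(OCc3ccccc3)cc2)cc1
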